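**Plan**

- Numbering: chroman-4-one locants for the core (O1, C2, C3, C4, C4a, C5–C8, C8a; ring A = pyranone, ring B = carbocycle); C1' is the side-chain CH that bears propyl. In ring B, C7 is a ketone held between quaternary C8 and C6, and C5–C6–C1'–CH2–CO2H is a 3-propylglutaric acid chain, so C6–C7 is a Claisen bond between a C5-ketone enolate and an ester on C8.
- Retrosynthesis: the carboxylic ester C–O, then C6–C7 (opens ring B), then C4a–C5 (acylation of a 5-metallated pyranone), then O1–C8a and C4–C4a (ring A from a β-hydroxy ynone), then the two C8–CH2 bonds (alkylations of methyl acetoacetate).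
- Forward: fragment 1 (quaternary alkynyl ester from (R)-limonene and methyl acetoacetate) and fragment 2 (syn-aldol Weinreb amide) give the ynone. Ring A closes by 6-endo oxa-Michael addition, C4a is iodinated and acylated with fragment 3 (3-propylglutaric half-ester chloride), ring B closes last, and saponification ends the route.
- Stereochemistry: the side-chain centre comes from (R)-limonene; C8 from prenylation of a valine-derived chiral enamine; C2 and C3 from an Evans syn-aldol reaction; C1' from alkaloid-mediated methanolysis of the prochiral anhydride; the closure of ring B creates no centre.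

Key step: step 17

Assumption: in step 7 the lithiated (S)-valine tert-butyl ester enamine in toluene–HMPA is taken to deliver the (2R) centre; this type of alkylation gives the opposite face when the lithium ligand is changed to THF, so the medium (or the (R)-valine ester) would be chosen to match.
Assumption: in step 14 quinine is taken to give the (R)-half-ester, by analogy with alkaloid-mediated openings of other 3-alkylglutaric anhydrides; quinidine, its pseudo-enantiomer, would be used if the sense proves opposite.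
Remark: the bicyclic products are drawn as the 5-hydroxy-4,7-dione tautomer of the target SMILES; the enol tautomers of the trione interconvert.

Step 1
Reactants: 1 (R)-limonene
Product: 3 methyl (3R)-6-oxo-3-(prop-1-en-2-yl)heptanoate, via methoxy hydroperoxide 2 (not isolated)
Conditions: O3 (1 equiv), CH2Cl2/MeOH 5:1, NaHCO3, −78 °C (Sudan Red 7B end point); then Ac2O, Et3N, 0 °C → rt
Reagents that add atoms: ozone, [O-][O+]=O; methanol, CO
Why: Ozonolysis with terminus-differentiating work-up: ozone attacks the trisubstituted ring alkene faster than the isopropenyl group, methanol traps the carbonyl oxide formed at the former CH terminus, and Ac2O/Et3N dehydrates the methoxy hydroperoxide to the methyl ester, the stereocentre coming unchanged from limonene.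

Step 2
Reactants: 3 methyl (3R)-6-oxo-3-(prop-1-en-2-yl)heptanoate
Product: 4 methyl (3R)-6-methyl-3-(prop-1-en-2-yl)hept-6-enoate
Conditions: Ph3PCH3Br, KOt-Bu, THF, 0 °C; then 3, 0 °C → rt
Reagents that add atoms: methyltriphenylphosphonium bromide, C[P+](c1ccccc1)(c1ccccc1)c1ccccc1.[Br-]
Why: Wittig methylenation is selective for the ketone over the methyl ester and does not touch the stereocentre, which is β to the ester.

Step 3
Reactants: 4 methyl (3R)-6-methyl-3-(prop-1-en-2-yl)hept-6-enoate
Product: 5 (3R)-6-methyl-3-(prop-1-en-2-yl)hept-6-enoic acid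
Conditions: LiOH·H2O, THF/MeOH/H2O, rt; then 1 M HCl
Reagents that add atoms: lithium hydroxide, [Li+].[OH-]
Why: Saponification of an unhindered methyl ester with no epimerisable centre next to the carboxyl group.

Step 4
Reactants: 5 (3R)-6-methyl-3-(prop-1-en-2-yl)hept-6-enoic acid
Product: 7 (3S)-3-(iodomethyl)-2,6-dimethylhepta-1,6-diene, via thiohydroxamate ester 6 (not isolated)
Conditions: 1-hydroxypyridine-2(1H)-thione, DCC, DMAP (cat.), CH2Cl2, 0 °C → rt, dark; then CHI3, benzene/cyclohexene, tungsten lamp, reflux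
Reagents that add atoms: iodoform, IC(I)I
Why: Barton decarboxylative iodination: photolysis of the thiohydroxamate ester releases the primary radical after loss of CO2, and iodine-atom transfer from iodoform should outrun 3-exo and 5-exo/6-endo attack on the two alkenes, so the neighbouring stereocentre is kept (the descriptor changes to S only through the priority of iodine).

Step 5
Reactants: 7 (3S)-3-(iodomethyl)-2,6-dimethylhepta-1,6-diene; 8 methyl acetoacetate
Product: 9 methyl (4R)-2-acetyl-7-methyl-4-(prop-1-en-2-yl)oct-7-enoate (both C2 epimers)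
Conditions: 8 (3 equiv), NaH, THF/DMF, 0 °C; then 7, 60 °C
Reagents that add atoms: none
Why: Acetoacetic ester alkylation: the soft, weakly basic sodium enolate displaces the primary iodide without E2 elimination, excess 8 suppresses dialkylation, and the C2 centre is left unassigned because the next step erases it.

Step 6
Reactants: 9 methyl (4R)-2-acetyl-7-methyl-4-(prop-1-en-2-yl)oct-7-enoate; 10 tert-butyl L-valinate (from its commercial hydrochloride)
Product: 11 (Z)-enamino ester, methyl (2Z,4R)-2-[1-({(2S)-1-tert-butoxy-3-methyl-1-oxobutan-2-yl}amino)ethylidene]-7-methyl-4-(prop-1-en-2-yl)oct-7-enoate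
Conditions: 10 (1.2 equiv), BF3·OEt2 (cat.), toluene, reflux, Dean–Stark trap
Reagents that add atoms: none
Why: Acid-catalysed condensation of the ketone with the primary amine under azeotropic water removal (enamine formation) gives the hydrogen-bonded (Z)-enamino ester, which removes the C2 centre and installs the auxiliary.

Step 7
Reactants: 11 (Z)-enamino ester
Product: 13 methyl (2R,4R)-2-acetyl-7-methyl-2-(3-methylbut-2-en-1-yl)-4-(prop-1-en-2-yl)oct-7-enoate, via alkylated imine 12 (not isolated)
Conditions: LiN(i-Pr)2, toluene, −78 °C; HMPA (1 equiv); prenyl bromide, −78 → −40 °C; then 1 M aq. HCl, THF, 0 °C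
Reagents that add atoms: 1-bromo-3-methylbut-2-ene, CC(C)=CCBr; water, O
Why: Alkylation of a chiral lithiated enamine: lithium is chelated by the nitrogen and both ester carbonyls, the valine isopropyl group shields one face and HMPA fills the fourth site, so prenyl bromide should enter from one face and set the quaternary centre as (2R), after which mild acid hydrolyses the imine and returns the auxiliary.

Step 8
Reactants: 13 methyl (2R,4R)-2-acetyl-7-methyl-2-(3-methylbut-2-en-1-yl)-4-(prop-1-en-2-yl)oct-7-enoate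
Product: 15 methyl (2R,4R)-2-ethynyl-7-methyl-2-(3-methylbut-2-en-1-yl)-4-(prop-1-en-2-yl)oct-7-enoate, via enol phosphate 14 (not isolated)
Conditions: LiN(i-Pr)2 (1.1 equiv), THF, −78 °C; ClP(O)(OEt)2, −78 °C → rt; then LiN(i-Pr)2 (2.3 equiv), THF, −78 °C → rt; aq. NH4Cl
Reagents that add atoms: none
Why: Conversion of a methyl ketone into a terminal alkyne by enol phosphate formation and base-induced elimination: enolisation can occur only at the methyl group because the other α-carbon is quaternary, and that centre has no proton to lose.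

Step 9
Reactants: 16 (S)-4-benzyl-3-propionyloxazolidin-2-one; 17 acetaldehyde
Product: 18 (4S)-4-benzyl-3-[(2S,3R)-3-hydroxy-2-methylbutanoyl]oxazolidin-2-one
Conditions: Bu2BOTf, i-Pr2NEt, CH2Cl2, −78 → 0 °C; then 17, −78 → 0 °C; pH 7 buffer, MeOH, H2O2, 0 °C
Reagents that add atoms: none
Why: Evans syn-aldol reaction: the (Z)-boron enolate reacts through a chair Zimmerman–Traxler transition state on the face away from the benzyl group, which sets (2S,3R).

Step 10
Reactants: 18 (4S)-4-benzyl-3-[(2S,3R)-3-hydroxy-2-methylbutanoyl]oxazolidin-2-one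
Product: 19 (2S,3R)-3-hydroxy-N-methoxy-N,2-dimethylbutanamide
Conditions: MeONHMe·HCl, AlMe3, CH2Cl2, −15 → 0 °C; aq. KNaC4H4O6 work-up
Reagents that add atoms: N,O-dimethylhydroxylamine hydrochloride, CNOC.Cl
Why: Aluminium-amide transamidation to the Weinreb amide is assisted by the free β-hydroxyl, cleaves only the exocyclic imide carbonyl and does not epimerise the α-centre.

Step 11
Reactants: 15 methyl (2R,4R)-2-ethynyl-7-methyl-2-(3-methylbut-2-en-1-yl)-4-(prop-1-en-2-yl)oct-7-enoate; 19 (2S,3R)-3-hydroxy-N-methoxy-N,2-dimethylbutanamide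
Product: 20 methyl (2R,4R)-2-[(4S,5R)-5-hydroxy-4-methyl-3-oxohex-1-yn-1-yl]-7-methyl-2-(3-methylbut-2-en-1-yl)-4-(prop-1-en-2-yl)oct-7-enoate
Conditions: 15 (1.2 equiv), LiN(i-Pr)2, THF, −78 °C; add 19 pretreated with i-PrMgCl (1 equiv, THF, −20 °C); −78 → 0 °C; aq. NH4Cl
Reagents that add atoms: none
Why: Weinreb ketone synthesis with a lithium acetylide: the hydroxyl is masked as its magnesium alkoxide, the chelated tetrahedral intermediate prevents over-addition, and the hindered quaternary methyl ester is not attacked at low temperature.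

Step 12
Reactants: 20 β-hydroxy ynone
Product: 21 methyl (2R,4R)-2-[(2R,3S)-2,3-dimethyl-4-oxo-3,4-dihydro-2H-pyran-6-yl]-7-methyl-2-(3-methylbut-2-en-1-yl)-4-(prop-1-en-2-yl)oct-7-enoate
Conditions: TsOH·H2O (0.1 equiv), CH2Cl2, 0 °C → rt
Reagents that add atoms: none
Why: Brønsted-acid-catalysed 6-endo-dig oxa-Michael addition of the hydroxyl to the ynone closes ring A with oxygen on C8a by necessity (attack at the α-carbon is electronically mismatched), and the syn-aldol centres are carried unchanged into the cis-2,3-dimethyl ring.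

Step 13
Reactants: 21 dihydropyranone
Product: 22 methyl (2R,4R)-2-[(2R,3S)-5-iodo-2,3-dimethyl-4-oxo-3,4-dihydro-2H-pyran-6-yl]-7-methyl-2-(3-methylbut-2-en-1-yl)-4-(prop-1-en-2-yl)oct-7-enoate
Conditions: I2 (2 equiv), pyridine/CH2Cl2 1:1, 0 °C → rt, dark; aq. Na2S2O3
Reagents that add atoms: iodine, II
Why: α-Iodination of an enone with I2/pyridine: the enol-ether-like C4a of the vinylogous ester is the most nucleophilic carbon and pyridine removes its proton, while without a stronger iodonium source the isolated alkenes add iodine only reversibly.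

Step 14
Reactants: 23 3-propylglutaric anhydride
Product: 24 (3R)-5-methoxy-5-oxo-3-propylpentanoic acid
Conditions: quinine (1.1 equiv), MeOH (3 equiv), toluene, −55 °C; 1 M HCl wash
Reagents that add atoms: methanol, CO
Why: Alkaloid-mediated desymmetrising methanolysis of a prochiral anhydride: the quinine–methanol complex differentiates the two enantiotopic carbonyl groups and so sets the (R) centre that becomes C1'.

Step 15
Reactants: 24 (3R)-5-methoxy-5-oxo-3-propylpentanoic acid
Product: 25 methyl (3S)-5-chloro-5-oxo-3-propylpentanoate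
Conditions: (COCl)2, DMF (cat.), CH2Cl2, 0 °C → rt; used crude at once
Reagents that add atoms: oxalyl chloride, O=C(Cl)C(Cl)=O
Why: Acid chloride formation under Vilsmeier catalysis leaves the centre (β to both carbonyls) untouched, the descriptor changing only by priority, and immediate use avoids scrambling through the symmetric cyclic anhydride.

Step 16
Reactants: 22 5-iodopyranone; 25 methyl (3S)-5-chloro-5-oxo-3-propylpentanoate
Product: 27 methyl (2R,4R)-2-{(2R,3S)-5-[(3R)-5-methoxy-5-oxo-3-propylpentanoyl]-2,3-dimethyl-4-oxo-3,4-dihydro-2H-pyran-6-yl}-7-methyl-2-(3-methylbut-2-en-1-yl)-4-(prop-1-en-2-yl)oct-7-enoate, via alkenylzinc iodide 26 (not isolated)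
Conditions: Zn dust (activated with BrCH2CH2Br and Me3SiCl), LiCl, THF, 25 °C; then 25 (1.3 equiv), Pd(PPh3)4 (5 mol %), THF, 0 °C → rt
Reagents that add atoms: none
Why: Direct insertion of LiCl-activated zinc into the C–I bond gives an alkenylzinc that tolerates the ketone and ester groups, and Pd(PPh3)4-catalysed Negishi acylation with the acid chloride forms the C4a–C5 ketone bond exactly where the iodine stood.

Step 17
Reactants: 27 acylpyranone diester
Product: 28 methyl (3S)-3-{(2R,3S,8R)-5-hydroxy-2,3-dimethyl-8-(3-methylbut-2-en-1-yl)-8-[(2R)-5-methyl-2-(prop-1-en-2-yl)hex-5-en-1-yl]-4,7-dioxo-3,4,7,8-tetrahydro-2H-chromen-6-yl}hexanoate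
Conditions: LiN(SiMe3)2 (2.2 equiv), THF, −78 → −20 °C; 1 M HCl quench at −78 °C
Reagents that add atoms: none
Why: LiN(SiMe3)2 removes a proton from the C6 methylene next to the C5 ketone, the enolate carbon adds to the C7 methyl ester on quaternary C8, methoxide leaves, and the new 1,3-diketone is deprotonated at once to a delocalised trione enolate that drives the equilibrium. The closest known reaction type is the Dieckmann (intramolecular Claisen) condensation of keto esters to cyclic 1,3-diones, as used for acylphloroglucinol-type triones. Ring B (C4a, C5, C6, C7, C8, C8a) closes in a 6-(enolendo)-exo-trig mode, the enolate C5=C6 bond lying inside the new ring and the ester carbonyl outside it. No stereocentre is created; C8, C1', C2, C3 and the side-chain centre are carried in from 27, and the C1' descriptor changes from R to S only because C6 gains priority. The step needs deprotonation at C6 and not at C3 or next to the chain ester: C6–H is the most acidic unhindered proton, a C3 enolate could reach C7 only through a bridged ring with a bridgehead alkene, and the chain-ester enolate would have to close an eight-membered ring. Low temperature, a limited amount of base and the negative charge of the product enolate should protect C3 from epimerisation and ring A from E1cB opening.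

Step 18
Reactants: 28 methyl ester of the target
Product: 29 CNP0294320.1, (3S)-3-{(2R,3S,8R)-5-hydroxy-2,3-dimethyl-8-(3-methylbut-2-en-1-yl)-8-[(2R)-5-methyl-2-(prop-1-en-2-yl)hex-5-en-1-yl]-4,7-dioxo-3,4,7,8-tetrahydro-2H-chromen-6-yl}hexanoic acid
Conditions: LiOH·H2O (5 equiv), THF/H2O 3:1, 0 °C → rt; 1 M HCl to pH 3
Reagents that add atoms: lithium hydroxide, [Li+].[OH-]
Why: Saponification of the unhindered chain ester; the acidic trione is present as its enolate, which shields the ring carbonyls from hydroxide and C3 from enolisation, and acidification returns the enol acid.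

**Compound list**

1 | (R)-limonene | CC1=CC[C@@H](CC1)C(C)=C | starting material
2 | (5R)-7-hydroperoxy-7-methoxy-5-(prop-1-en-2-yl)heptan-2-one (both C7 epimers) | CC(=O)CC[C@H](CC(OC)OO)C(=C)C | intermediate
3 | methyl (3R)-6-oxo-3-(prop-1-en-2-yl)heptanoate | CC(=O)CC[C@H](CC(=O)OC)C(=C)C | intermediate
4 | methyl (3R)-6-methyl-3-(prop-1-en-2-yl)hept-6-enoate | C=C(C)CC[C@H](CC(=O)OC)C(=C)C | intermediate
5 | (3R)-6-methyl-3-(prop-1-en-2-yl)hept-6-enoic acid | C=C(C)CC[C@H](CC(=O)O)C(=C)C | intermediate
6 | 2-thioxopyridin-1(2H)-yl (3R)-6-methyl-3-(prop-1-en-2-yl)hept-6-enoate | C=C(C)CC[C@H](CC(=O)ON1C=CC=CC1=S)C(=C)C | intermediate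
7 | (3S)-3-(iodomethyl)-2,6-dimethylhepta-1,6-diene | C=C(C)CC[C@H](CI)C(=C)C | intermediate
8 | methyl acetoacetate | CC(=O)CC(=O)OC | starting material
9 | methyl (4R)-2-acetyl-7-methyl-4-(prop-1-en-2-yl)oct-7-enoate (both C2 epimers) | C=C(C)CC[C@H](CC(C(C)=O)C(=O)OC)C(=C)C | intermediate
10 | tert-butyl L-valinate | CC(C)[C@H](N)C(=O)OC(C)(C)C | starting material
11 | methyl (2Z,4R)-2-[1-({(2S)-1-tert-butoxy-3-methyl-1-oxobutan-2-yl}amino)ethylidene]-7-methyl-4-(prop-1-en-2-yl)oct-7-enoate | C=C(C)CC[C@H](C/C(C(=O)OC)=C(\C)N[C@@H](C(C)C)C(=O)OC(C)(C)C)C(=C)C | intermediate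
12 | methyl (2R,4R)-2-[1-({(2S)-1-tert-butoxy-3-methyl-1-oxobutan-2-yl}imino)ethyl]-7-methyl-2-(3-methylbut-2-en-1-yl)-4-(prop-1-en-2-yl)oct-7-enoate | C=C(C)CC[C@H](C[C@@](CC=C(C)C)(C(=O)OC)C(C)=N[C@@H](C(C)C)C(=O)OC(C)(C)C)C(=C)C | intermediate
13 | methyl (2R,4R)-2-acetyl-7-methyl-2-(3-methylbut-2-en-1-yl)-4-(prop-1-en-2-yl)oct-7-enoate | C=C(C)CC[C@H](C[C@@](CC=C(C)C)(C(=O)OC)C(C)=O)C(=C)C | intermediate
14 | methyl (2R,4R)-2-{1-[(diethoxyphosphoryl)oxy]ethenyl}-7-methyl-2-(3-methylbut-2-en-1-yl)-4-(prop-1-en-2-yl)oct-7-enoate | C=C(C)CC[C@H](C[C@@](CC=C(C)C)(C(=O)OC)C(=C)OP(=O)(OCC)OCC)C(=C)C | intermediate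
15 | methyl (2R,4R)-2-ethynyl-7-methyl-2-(3-methylbut-2-en-1-yl)-4-(prop-1-en-2-yl)oct-7-enoate | C=C(C)CC[C@H](C[C@@](CC=C(C)C)(C(=O)OC)C#C)C(=C)C | intermediate
16 | (S)-4-benzyl-3-propionyloxazolidin-2-one | CCC(=O)N1[C@@H](Cc2ccccc2)COC1=O | starting material
17 | acetaldehyde | CC=O | starting material
18 | (4S)-4-benzyl-3-[(2S,3R)-3-hydroxy-2-methylbutanoyl]oxazolidin-2-one | O[C@H](C)[C@H](C)C(=O)N1[C@@H](Cc2ccccc2)COC1=O | intermediate
19 | (2S,3R)-3-hydroxy-N-methoxy-N,2-dimethylbutanamide | O[C@H](C)[C@H](C)C(=O)N(C)OC | intermediate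
20 | methyl (2R,4R)-2-[(4S,5R)-5-hydroxy-4-methyl-3-oxohex-1-yn-1-yl]-7-methyl-2-(3-methylbut-2-en-1-yl)-4-(prop-1-en-2-yl)oct-7-enoate | C=C(C)CC[C@H](C[C@@](CC=C(C)C)(C(=O)OC)C#CC(=O)[C@@H](C)[C@@H](C)O)C(=C)C | intermediate
21 | methyl (2R,4R)-2-[(2R,3S)-2,3-dimethyl-4-oxo-3,4-dihydro-2H-pyran-6-yl]-7-methyl-2-(3-methylbut-2-en-1-yl)-4-(prop-1-en-2-yl)oct-7-enoate | C=C(C)CC[C@H](C[C@@](CC=C(C)C)(C(=O)OC)C1=CC(=O)[C@@H](C)[C@@H](C)O1)C(=C)C | intermediate
22 | methyl (2R,4R)-2-[(2R,3S)-5-iodo-2,3-dimethyl-4-oxo-3,4-dihydro-2H-pyran-6-yl]-7-methyl-2-(3-methylbut-2-en-1-yl)-4-(prop-1-en-2-yl)oct-7-enoate | C=C(C)CC[C@H](C[C@@](CC=C(C)C)(C(=O)OC)C1=C(I)C(=O)[C@@H](C)[C@@H](C)O1)C(=C)C | intermediate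
23 | 3-propylglutaric anhydride (4-propyloxane-2,6-dione) | CCCC1CC(=O)OC(=O)C1 | starting material
24 | (3R)-5-methoxy-5-oxo-3-propylpentanoic acid | OC(=O)C[C@@H](CCC)CC(=O)OC | intermediate
25 | methyl (3S)-5-chloro-5-oxo-3-propylpentanoate | ClC(=O)C[C@@H](CCC)CC(=O)OC | intermediate
26 | alkenylzinc iodide: compound 22 with ZnI in place of iodine at C5 of the pyranone | C=C(C)CC[C@H](C[C@@](CC=C(C)C)(C(=O)OC)C1=C([Zn]I)C(=O)[C@@H](C)[C@@H](C)O1)C(=C)C | intermediate
27 | methyl (2R,4R)-2-{(2R,3S)-5-[(3R)-5-methoxy-5-oxo-3-propylpentanoyl]-2,3-dimethyl-4-oxo-3,4-dihydro-2H-pyran-6-yl}-7-methyl-2-(3-methylbut-2-en-1-yl)-4-(prop-1-en-2-yl)oct-7-enoate | C=C(C)CC[C@H](C[C@@](CC=C(C)C)(C(=O)OC)C1=C(C(=O)C[C@@H](CCC)CC(=O)OC)C(=O)[C@@H](C)[C@@H](C)O1)C(=C)C | intermediate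
28 | methyl (3S)-3-{(2R,3S,8R)-5-hydroxy-2,3-dimethyl-8-(3-methylbut-2-en-1-yl)-8-[(2R)-5-methyl-2-(prop-1-en-2-yl)hex-5-en-1-yl]-4,7-dioxo-3,4,7,8-tetrahydro-2H-chromen-6-yl}hexanoate | C=C(C)CC[C@H](C[C@@]1(CC=C(C)C)C(=O)C([C@@H](CCC)CC(=O)OC)=C(O)C2=C1O[C@H](C)[C@H](C)C2=O)C(=C)C | intermediate
29 | CNP0294320.1, (3S)-3-{(2R,3S,8R)-5-hydroxy-2,3-dimethyl-8-(3-methylbut-2-en-1-yl)-8-[(2R)-5-methyl-2-(prop-1-en-2-yl)hex-5-en-1-yl]-4,7-dioxo-3,4,7,8-tetrahydro-2H-chromen-6-yl}hexanoic acid | C=C(C)CC[C@H](C[C@@]1(CC=C(C)C)C(=O)C([C@@H](CCC)CC(=O)O)=C(O)C2=C1O[C@H](C)[C@H](C)C2=O)C(=C)C | target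

**Step count and risks**

Total step count: 18.
Longest linear sequence: 14 steps from (R)-limonene (steps 1–8, 11–13, 16–18).

Steps most likely to fail:

Step 16. Zinc insertion may stall, or the alkenylzinc may be protonated instead of acylated, because C4a is wedged between the ring carbonyl and the quaternary centre and transmetalation to the acylpalladium species is slow. The fallback replaces acylation by addition to an aldehyde followed by oxidation. It sets out from 22 and 25: reduction of 25 with LiAlH(Ot-Bu)3 (THF, −78 °C) gives the aldehyde methyl (3R)-5-oxo-3-propylpentanoate F1. Nozaki–Hiyama–Kishi coupling of 22 with F1 (CrCl2, NiCl2 cat., DMSO, rt) gives the allylic alcohol methyl (2R,4R)-2-{(2R,3S)-5-[(3R)-1-hydroxy-5-methoxy-5-oxo-3-propylpentyl]-2,3-dimethyl-4-oxo-3,4-dihydro-2H-pyran-6-yl}-7-methyl-2-(3-methylbut-2-en-1-yl)-4-(prop-1-en-2-yl)oct-7-enoate F2 as a mixture of carbinol epimers. Dess–Martin oxidation (NaHCO3, CH2Cl2) removes the new centre and comes back to the route at 27.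

Step 13. The hindered vinylogous ester may react too slowly, so that electrophilic iodine is consumed by the three isolated alkenes (addition, or iodolactonisation through the neighbouring ester). The fallback introduces iodine before ring A is closed, on a far more nucleophilic carbon. It sets out from 20: conjugate addition of Me2NH (THF/EtOH, rt) gives the enaminone methyl (2R,4R)-2-[(4S,5R)-1-(dimethylamino)-5-hydroxy-4-methyl-3-oxohex-1-en-1-yl]-7-methyl-2-(3-methylbut-2-en-1-yl)-4-(prop-1-en-2-yl)oct-7-enoate F3. Treatment with I2 (1.1 equiv, CH2Cl2, rt) iodinates the α-carbon of the vinylogous amide, the hydroxyl closes on the iminium carbon and dimethylamine is lost (the iodocyclisation of enaminones known from 3-iodochromone synthesis). This comes back to the route at 22.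

Step 7. Facial discrimination may be poor, or enamine formation and alkylation may be sluggish, because the α-substituent is β-branched and bulky. The fallback gives up auxiliary control in favour of diastereomer separation. It sets out from 9, which is prenylated directly (K2CO3, prenyl bromide, acetone, reflux) to give 13 together with its C2 epimer methyl (2S,4R)-2-acetyl-7-methyl-2-(3-methylbut-2-en-1-yl)-4-(prop-1-en-2-yl)oct-7-enoate F4. The two are diastereomers because of the fixed C4 centre and would be separated by preparative HPLC; the route is rejoined at 13.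

Further compounds
F1 | step 16 | methyl (3R)-5-oxo-3-propylpentanoate | O=CC[C@@H](CCC)CC(=O)OC
F2 | step 16 | methyl (2R,4R)-2-{(2R,3S)-5-[(3R)-1-hydroxy-5-methoxy-5-oxo-3-propylpentyl]-2,3-dimethyl-4-oxo-3,4-dihydro-2H-pyran-6-yl}-7-methyl-2-(3-methylbut-2-en-1-yl)-4-(prop-1-en-2-yl)oct-7-enoate (both carbinol epimers) | C=C(C)CC[C@H](C[C@@](CC=C(C)C)(C(=O)OC)C1=C(C(O)C[C@@H](CCC)CC(=O)OC)C(=O)[C@@H](C)[C@@H](C)O1)C(=C)C
F3 | step 13 | methyl (2R,4R)-2-[(4S,5R)-1-(dimethylamino)-5-hydroxy-4-methyl-3-oxohex-1-en-1-yl]-7-methyl-2-(3-methylbut-2-en-1-yl)-4-(prop-1-en-2-yl)oct-7-enoate (alkene geometry not fixed) | C=C(C)CC[C@H](C[C@@](CC=C(C)C)(C(=O)OC)C(N(C)C)=CC(=O)[C@@H](C)[C@@H](C)O)C(=C)C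
F4 | step 7 | methyl (2S,4R)-2-acetyl-7-methyl-2-(3-methylbut-2-en-1-yl)-4-(prop-1-en-2-yl)oct-7-enoate | C=C(C)CC[C@H](C[C@](CC=C(C)C)(C(=O)OC)C(C)=O)C(=C)C
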